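Everything rests on one disconnection: the formyl group at ring A C3 is traced back to a methyl group, so that all four aryl methyls arrive with 2,5-dimethylbenzoquinone and atraric acid. The key step exploits the position of this C3 methyl, flanked by the free C2 hydroxyl and the ketal-bound C4 oxygen of the electron-rich ring A: DDQ in wet dioxane should convert it in one operation, through an ortho-quinone methide, into the aldehyde and leave the other three methyls alone. The precursor is the complete depside, ring A carrying its C4,C5 catechol as an acetonide and a free C2 phenol, ring B being the atraric acid unit.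

Key step: step 8

Remark: ring A is the benzoyl ring, numbered from its carbonyl-bearing carbon (ring A C1 = benzodioxole C5, C2 = C6, C3 = C7, C4 = C7a, C5 = C3a, C6 = C4); ring B is the atraric acid ring; atraric acid is the methyl ester itself; the target has no stereocentre, so nothing stereochemical has to be set.

Step 1
Reactants: 1 (2,5-dimethyl-1,4-benzoquinone)
Product: 2 (3,6-dimethylbenzene-1,2,4-triyl triacetate)
Conditions: Ac2O, BF3·OEt2 (cat.), 40 °C
Reagents that add atoms: acetic anhydride, CC(=O)OC(C)=O
Why: Thiele–Winter acetoxylation, in which acid-activated conjugate addition of acetate to the quinone (its two free ring positions are equivalent) is followed by enolisation and O-acetylation, should give a single triacetate whose methyl between two oxygens is the future ring A C3 methyl.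

Step 2
Reactants: 2 (3,6-dimethylbenzene-1,2,4-triyl triacetate); 3 (2,2-dimethoxypropane)
Product: 5 acetonide phenol (2,2,4,7-tetramethyl-1,3-benzodioxol-5-ol), via 3,6-dimethylbenzene-1,2,4-triol 4 (not isolated)
Conditions: HCl (cat.), MeOH, 50 °C, Ar; evaporate; then 3, TsOH·H2O (cat.), toluene, reflux, 4 Å MS (Soxhlet), Ar
Reagents that add atoms: none
Why: Acid-catalysed transesterification with methanol should free the triol, and ketal exchange with 3 can close a five-membered dioxole only across the two adjacent hydroxyls, so the isolated hydroxyl stays free while argon guards the easily autoxidised triol.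

Step 3
Reactants: 5 acetonide phenol (2,2,4,7-tetramethyl-1,3-benzodioxol-5-ol)
Product: 6 benzyl ether (5-(benzyloxy)-2,2,4,7-tetramethyl-1,3-benzodioxole)
Conditions: BnBr, K2CO3, DMF, rt
Reagents that add atoms: benzyl bromide, BrCc1ccccc1
Why: Williamson etherification of the phenoxide should be clean, and the benzyl ether is chosen because hydrogenolysis later removes it without touching the ketal or the esters.

Step 4
Reactants: 6 benzyl ether (5-(benzyloxy)-2,2,4,7-tetramethyl-1,3-benzodioxole)
Product: 7 aryl bromide (5-(benzyloxy)-6-bromo-2,2,4,7-tetramethyl-1,3-benzodioxole)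
Conditions: NBS, MeCN, 0 °C, dark
Reagents that add atoms: N-bromosuccinimide, O=C1CCC(=O)N1Br
Why: Electrophilic aromatic bromination should occur at the single unsubstituted ring carbon, which is ortho to the benzyloxy group and para to a dioxole oxygen, while the polar solvent and exclusion of light suppress radical bromination of the methyls.

Step 5
Reactants: 7 aryl bromide (5-(benzyloxy)-6-bromo-2,2,4,7-tetramethyl-1,3-benzodioxole)
Product: 9 acid (6-(benzyloxy)-2,2,4,7-tetramethyl-1,3-benzodioxole-5-carboxylic acid), via aryllithium 8 (not isolated)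
Conditions: n-BuLi, THF, −78 °C; CO2, −78 °C → rt; aq. HCl
Reagents that add atoms: carbon dioxide, O=C=O
Why: Bromine–lithium exchange at −78 °C is faster than any deprotonation, and carboxylation of the aryllithium with CO2 should place the future depside carbonyl carbon on ring A C1.

Step 6
Reactants: 9 acid (6-(benzyloxy)-2,2,4,7-tetramethyl-1,3-benzodioxole-5-carboxylic acid); 10 atraric acid (methyl 2,4-dihydroxy-3,6-dimethylbenzoate)
Product: 12 benzyl depside (methyl 4-{[6-(benzyloxy)-2,2,4,7-tetramethyl-1,3-benzodioxole-5-carbonyl]oxy}-2-hydroxy-3,6-dimethylbenzoate), via mixed trifluoroacetic anhydride 11 (not isolated)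
Conditions: (CF3CO)2O, toluene, 0 °C → rt
Reagents that add atoms: none
Why: Esterification through the mixed trifluoroacetic anhydride, which ionises readily to an acylium ion when both ortho positions are substituted, should acylate the C4 hydroxyl of 10 and not its C2 hydroxyl, which is chelated to the ester carbonyl and flanked on both sides.

Step 7
Reactants: 12 benzyl depside (methyl 4-{[6-(benzyloxy)-2,2,4,7-tetramethyl-1,3-benzodioxole-5-carbonyl]oxy}-2-hydroxy-3,6-dimethylbenzoate)
Product: 13 methyl depside (methyl 2-hydroxy-4-[(6-hydroxy-2,2,4,7-tetramethyl-1,3-benzodioxole-5-carbonyl)oxy]-3,6-dimethylbenzoate)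
Conditions: H2 (1 atm), 10% Pd/C, EtOAc, rt
Reagents that add atoms: none
Why: Hydrogenolysis of the benzyl aryl ether over palladium on carbon should free the C2 phenol, whereas the aryl ester, the methyl ester and the ketal are inert under these neutral conditions.

Step 8
Reactants: 13 methyl depside (methyl 2-hydroxy-4-[(6-hydroxy-2,2,4,7-tetramethyl-1,3-benzodioxole-5-carbonyl)oxy]-3,6-dimethylbenzoate)
Product: 16 formyl depside (methyl 4-[(7-formyl-6-hydroxy-2,2,4-trimethyl-1,3-benzodioxole-5-carbonyl)oxy]-2-hydroxy-3,6-dimethylbenzoate), via ortho-quinone methide 14 (not isolated), via hydroxymethyl depside 15 (not isolated)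
Conditions: DDQ (2.2 equiv), 1,4-dioxane/H2O (20:1), rt, dark, Ar
Reagents that add atoms: water, O
Why: Hydride transfer from the C3 methyl of ring A to DDQ should give a benzylic cation that both flanking oxygens (the C2 hydroxyl and the C4 ketal oxygen) stabilise; loss of the phenolic proton turns it into ortho-quinone methide 14, conjugate addition of water at the exocyclic carbon gives carbinol 15, and a second hydride transfer from the CH2OH group delivers aldehyde 16. The closest known reaction type is the DDQ oxidation of methyl groups ortho or para to a phenolic oxygen on electron-rich arenes to hydroxybenzaldehydes by way of quinone methides. No ring is closed, no skeletal bond is formed and no stereocentre arises. Site selectivity among the four aryl methyls is expected because only the C3 methyl has two ortho oxygen donors, one of them a free phenol, whereas the C6 methyl of ring A is flanked by a single oxygen and by the electron-withdrawing carbonyl, and both methyls of ring B sit on a ring deactivated by an ester and an acyloxy group. Oxidation of the ring itself is held back by the ketal, which rules out an ortho-quinone, by the hydrogen bond of the C2 hydroxyl to the depside carbonyl, and by the low water content, which slows the attack at C5 that would lead to a para-quinone. The aldehyde formed is chelated to the C2 hydroxyl and withdraws electron density from ring A, so the oxidation should stop at 16.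

Step 9
Reactants: 16 formyl depside (methyl 4-[(7-formyl-6-hydroxy-2,2,4-trimethyl-1,3-benzodioxole-5-carbonyl)oxy]-2-hydroxy-3,6-dimethylbenzoate)
Product: 17 target (methyl 4-[(3-formyl-2,4,5-trihydroxy-6-methylbenzoyl)oxy]-2-hydroxy-3,6-dimethylbenzoate)
Conditions: CF3CO2H/H2O (9:1), rt, Ar
Reagents that add atoms: none
Why: Acid-catalysed hydrolysis of the cyclic ketal should release the catechol and acetone, while both esters and the chelated aldehyde tolerate aqueous trifluoroacetic acid at room temperature and argon keeps the hydroxyhydroquinone from autoxidising.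

Compound list
1 | 2,5-dimethyl-1,4-benzoquinone | CC1=CC(=O)C(C)=CC1=O | starting material
2 | 3,6-dimethylbenzene-1,2,4-triyl triacetate | CC(=O)Oc1cc(C)c(OC(C)=O)c(OC(C)=O)c1C | intermediate
3 | 2,2-dimethoxypropane | COC(C)(C)OC | starting material
4 | 3,6-dimethylbenzene-1,2,4-triol | Cc1cc(O)c(C)c(O)c1O | intermediate
5 | 2,2,4,7-tetramethyl-1,3-benzodioxol-5-ol | CC1(C)Oc2c(C)c(O)cc(C)c2O1 | intermediate
6 | 5-(benzyloxy)-2,2,4,7-tetramethyl-1,3-benzodioxole | CC1(C)Oc2c(C)c(OCc3ccccc3)cc(C)c2O1 | intermediate
7 | 5-(benzyloxy)-6-bromo-2,2,4,7-tetramethyl-1,3-benzodioxole | CC1(C)Oc2c(C)c(OCc3ccccc3)c(Br)c(C)c2O1 | intermediate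
8 | [6-(benzyloxy)-2,2,4,7-tetramethyl-1,3-benzodioxol-5-yl]lithium | [Li]c1c(C)c2OC(C)(C)Oc2c(C)c1OCc1ccccc1 | intermediate
9 | 6-(benzyloxy)-2,2,4,7-tetramethyl-1,3-benzodioxole-5-carboxylic acid | OC(=O)c1c(C)c2OC(C)(C)Oc2c(C)c1OCc1ccccc1 | intermediate
10 | atraric acid (methyl 2,4-dihydroxy-3,6-dimethylbenzoate) | COC(=O)c1c(C)cc(O)c(C)c1O | starting material
11 | 6-(benzyloxy)-2,2,4,7-tetramethyl-1,3-benzodioxole-5-carboxylic trifluoroacetic anhydride | O=C(OC(=O)C(F)(F)F)c1c(C)c2OC(C)(C)Oc2c(C)c1OCc1ccccc1 | intermediate
12 | methyl 4-{[6-(benzyloxy)-2,2,4,7-tetramethyl-1,3-benzodioxole-5-carbonyl]oxy}-2-hydroxy-3,6-dimethylbenzoate | COC(=O)c1c(C)cc(OC(=O)c2c(C)c3OC(C)(C)Oc3c(C)c2OCc2ccccc2)c(C)c1O | intermediate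
13 | methyl 2-hydroxy-4-[(6-hydroxy-2,2,4,7-tetramethyl-1,3-benzodioxole-5-carbonyl)oxy]-3,6-dimethylbenzoate | COC(=O)c1c(C)cc(OC(=O)c2c(C)c3OC(C)(C)Oc3c(C)c2O)c(C)c1O | intermediate
14 | methyl 2-hydroxy-3,6-dimethyl-4-[(2,2,4-trimethyl-7-methylidene-6-oxo-6,7-dihydro-1,3-benzodioxole-5-carbonyl)oxy]benzoate | COC(=O)c1c(C)cc(OC(=O)C2=C(C)C3=C(OC(C)(C)O3)C(=C)C2=O)c(C)c1O | intermediate
15 | methyl 2-hydroxy-4-{[6-hydroxy-7-(hydroxymethyl)-2,2,4-trimethyl-1,3-benzodioxole-5-carbonyl]oxy}-3,6-dimethylbenzoate | COC(=O)c1c(C)cc(OC(=O)c2c(C)c3OC(C)(C)Oc3c(CO)c2O)c(C)c1O | intermediate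
16 | methyl 4-[(7-formyl-6-hydroxy-2,2,4-trimethyl-1,3-benzodioxole-5-carbonyl)oxy]-2-hydroxy-3,6-dimethylbenzoate | COC(=O)c1c(C)cc(OC(=O)c2c(C)c3OC(C)(C)Oc3c(C=O)c2O)c(C)c1O | intermediate
17 | methyl 4-[(3-formyl-2,4,5-trihydroxy-6-methylbenzoyl)oxy]-2-hydroxy-3,6-dimethylbenzoate | COC(=O)c1c(C)cc(OC(=O)c2c(C)c(O)c(O)c(C=O)c2O)c(C)c1O | target

Total step count: 9. Longest linear sequence: 9 steps (1 to 17; atraric acid 10 enters at step 6).

Steps most likely to fail

Step 8. The oxidant may attack the nucleus of ring A in place of the C3 methyl. The C2 hydroxyl stands para to the C5 ketal oxygen, so a two-electron oxidation followed by attack of water at C5 and loss of acetone would lead to a hydroxy-para-quinone. Partial oxidation at the C6 methyl is a lesser concern. In the fallback, the C3 carbon is brought in as a formyl group by electrophilic substitution on a ring A that bears hydrogen at C3. It sets out from atraric acid 10 (and reuses 3) and comes back at 16. Commercial 2,4-dihydroxy-6-methylbenzaldehyde F1 would undergo Dakin oxidation (H2O2, aq. NaOH, Ar, then acid) to 6-methylbenzene-1,2,4-triol F2. Ketalisation with 3 and catalytic TsOH·H2O as in step 2 would give 2,2,7-trimethyl-1,3-benzodioxol-5-ol F3. Benzylation as in step 3 would give 6-(benzyloxy)-2,2,4-trimethyl-1,3-benzodioxole F4. NBS should brominate it para to a dioxole oxygen and ortho to the benzyloxy group, giving 6-(benzyloxy)-5-bromo-2,2,4-trimethyl-1,3-benzodioxole F5. Bromine–lithium exchange and CO2 as in step 5 would give 6-(benzyloxy)-2,2,4-trimethyl-1,3-benzodioxole-5-carboxylic acid F6. Coupling with 10 as in step 6 would give methyl 4-{[6-(benzyloxy)-2,2,4-trimethyl-1,3-benzodioxole-5-carbonyl]oxy}-2-hydroxy-3,6-dimethylbenzoate F7, and hydrogenolysis as in step 7 would give methyl 2-hydroxy-4-[(6-hydroxy-2,2,4-trimethyl-1,3-benzodioxole-5-carbonyl)oxy]-3,6-dimethylbenzoate F8. Rieche formylation of F8 (Cl2CHOMe, TiCl4, CH2Cl2, −78 to 0 °C), directed by the titanium-bound C2 phenoxide to the only free position of the more electron-rich ring A, should then give 16. Any material that loses the ketal under TiCl4 would already be the target 17.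

Step 6. Acyl transfer to the phenol may be slow at the doubly ortho-substituted carbonyl. Meanwhile the trifluoroacetic acid formed could open the ketal, or the anhydride could cap the phenol of 10. The fallback replaces the acid-mediated mixed anhydride by base-mediated acylation with an isolated acid chloride; it sets out from 9 and comes back at 12. Acid 9 and 1-chloro-N,N,2-trimethylprop-1-en-1-amine in CH2Cl2 would give, under neutral conditions, 6-(benzyloxy)-2,2,4,7-tetramethyl-1,3-benzodioxole-5-carbonyl chloride F9. With 10, Et3N and catalytic DMAP in CH2Cl2, F9 should acylate the more acidic, unchelated C4 hydroxyl to give 12.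

Step 5. The aryllithium sits between a benzyloxy group and a methyl group. It may be lost through proton transfer from the benzylic OCH2, through alkylation by the butyl bromide formed in the exchange, or through a second addition to the carboxylate. The fallback introduces the carboxyl carbon by electrophilic formylation and oxidises it, with no organolithium; it sets out from 5 and comes back at 9. Magnesium-mediated ortho-formylation of 5 (MgCl2, Et3N, paraformaldehyde, MeCN, reflux) at its only free ring position would give 6-hydroxy-2,2,4,7-tetramethyl-1,3-benzodioxole-5-carbaldehyde F10. Benzylation (BnBr, K2CO3, DMF) would give 6-(benzyloxy)-2,2,4,7-tetramethyl-1,3-benzodioxole-5-carbaldehyde F11. Pinnick oxidation (NaClO2, NaH2PO4, 2-methylbut-2-ene, t-BuOH/H2O), which cannot chlorinate the fully substituted ring, should give 9.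

Further compounds
F1 | step 8 | 2,4-dihydroxy-6-methylbenzaldehyde | Cc1cc(O)cc(O)c1C=O
F2 | step 8 | 6-methylbenzene-1,2,4-triol | Cc1cc(O)cc(O)c1O
F3 | step 8 | 2,2,7-trimethyl-1,3-benzodioxol-5-ol | CC1(C)Oc2cc(O)cc(C)c2O1
F4 | step 8 | 6-(benzyloxy)-2,2,4-trimethyl-1,3-benzodioxole | CC1(C)Oc2cc(OCc3ccccc3)cc(C)c2O1
F5 | step 8 | 6-(benzyloxy)-5-bromo-2,2,4-trimethyl-1,3-benzodioxole | CC1(C)Oc2cc(OCc3ccccc3)c(Br)c(C)c2O1
F6 | step 8 | 6-(benzyloxy)-2,2,4-trimethyl-1,3-benzodioxole-5-carboxylic acid | OC(=O)c1c(C)c2OC(C)(C)Oc2cc1OCc1ccccc1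
F7 | step 8 | methyl 4-{[6-(benzyloxy)-2,2,4-trimethyl-1,3-benzodioxole-5-carbonyl]oxy}-2-hydroxy-3,6-dimethylbenzoate | COC(=O)c1c(C)cc(OC(=O)c2c(C)c3OC(C)(C)Oc3cc2OCc2ccccc2)c(C)c1O
F8 | step 8 | methyl 2-hydroxy-4-[(6-hydroxy-2,2,4-trimethyl-1,3-benzodioxole-5-carbonyl)oxy]-3,6-dimethylbenzoate | COC(=O)c1c(C)cc(OC(=O)c2c(C)c3OC(C)(C)Oc3cc2O)c(C)c1O
F9 | step 6 | 6-(benzyloxy)-2,2,4,7-tetramethyl-1,3-benzodioxole-5-carbonyl chloride | O=C(Cl)c1c(C)c2OC(C)(C)Oc2c(C)c1OCc1ccccc1
F10 | step 5 | 6-hydroxy-2,2,4,7-tetramethyl-1,3-benzodioxole-5-carbaldehyde | O=Cc1c(C)c2OC(C)(C)Oc2c(C)c1O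
F11 | step 5 | 6-(benzyloxy)-2,2,4,7-tetramethyl-1,3-benzodioxole-5-carbaldehyde | O=Cc1c(C)c2OC(C)(C)Oc2c(C)c1OCc1ccccc1
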